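**Plan**
- Retrosynthesis: cut first the C5–CH2 bond of the prenyl group at the quaternary centre (dearomatising allylic alkylation), then the ring–acyl bond at C7, then the C2–C3 bond of the 2H-pyran. The ethynyl group, the isopropyl ether and the third ring oxygen then lead back to 4-methylresorcinol.
- Forward: the benzene ring comes from 4-methylresorcinol (third oxygen by formylation and Dakin oxidation, ortho-formyl to ethynyl, O-isopropyl). The pyran ring is closed on this arene, the 3-phenylpropanoyl group enters by directed lithiation, and the carbocycle is dearomatised last.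
- Enabling feature: C2 of the pyran is a gem-dimethyl carbon on the ring oxygen (a latent acetone oxocarbenium), and C3=C4 is a cis-alkene on C4a, the ring carbon ortho to that oxygen. An isopropyl ether on C8a and an ethynyl group on C4a therefore place the hydridic methine C–H 1,5 to the internal alkyne carbon.
- A catalytic internal redox (hydride shift, then C3–C2 bond formation) turns this simple pair into the ring and makes the quaternary C2 from a C–H bond, with no helper group to remove.
- Stereochemistry: the only stereocentre, C5 (S), is set in the last step by palladium-catalysed asymmetric allylic alkylation of the phenol under a chiral diphosphine ligand.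

Key step: step 7

Remark: chromene numbering (O1, C2, C3, C4, C4a, C5 to C8, C8a) is used throughout. The (R,R)-ligand is assumed to deliver the S centre; the sense of induction is to be confirmed by chiroptical analysis, and the antipodal ligand is the remedy if it is opposite.

**Route**

Step 1
Reactants: 1 4-methylbenzene-1,3-diol (4-methylresorcinol)
Product: 3 2,4-dihydroxy-5-methylbenzaldehyde, via benzylidene(dimethyl)iminium chloride 2 (not isolated)
Conditions: POCl3, DMF, MeCN, 0 °C to rt; then H2O, 50 °C
Reagents that add atoms: N,N-dimethylformamide CN(C)C=O; water O; phosphoryl chloride O=P(Cl)(Cl)Cl (chloride of 2 only)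
Why: Vilsmeier–Haack formylation, in which the chloroiminium electrophile should attack the one ring carbon that is ortho to one hydroxyl and para to the other, the iminium salt being hydrolysed on aqueous heating.

Step 2
Reactants: 3 2,4-dihydroxy-5-methylbenzaldehyde
Product: 4 2,4-bis(methoxymethoxy)-5-methylbenzaldehyde
Conditions: MOMCl, i-Pr2NEt, CH2Cl2, 0 °C to reflux
Reagents that add atoms: chloromethyl methyl ether COCCl
Why: Williamson-type O-alkylation of both phenols gives MOM ethers that mask them and later direct the lithiation.

Step 3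
Reactants: 4 2,4-bis(methoxymethoxy)-5-methylbenzaldehyde
Product: 6 2,4-bis(methoxymethoxy)-5-methylphenol, via aryl formate 5 (not isolated)
Conditions: mCPBA, CH2Cl2, 0 °C to rt; then K2CO3 (cat.), MeOH, rt
Reagents that add atoms: mCPBA OOC(=O)c1cccc(Cl)c1
Why: Baeyer–Villiger (Dakin-type) oxidation, in which the aryl group made electron-rich by its ortho and para alkoxy groups should migrate to oxygen, followed by methanolysis of the formate.

Step 4
Reactants: 6 2,4-bis(methoxymethoxy)-5-methylphenol
Product: 8 2-hydroxy-3,5-bis(methoxymethoxy)-6-methylbenzaldehyde, via ortho-hydroxymethylphenol magnesium salt 7 (not isolated)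
Conditions: MgCl2, Et3N, paraformaldehyde, MeCN, reflux
Reagents that add atoms: formaldehyde (from paraformaldehyde) C=O
Why: Casnati–Skattebøl ortho-formylation, in which the magnesium phenoxide should deliver formaldehyde to the single free ortho carbon and a second formaldehyde oxidises the benzylic alkoxide by hydride transfer.

Step 5
Reactants: 8 2-hydroxy-3,5-bis(methoxymethoxy)-6-methylbenzaldehyde
Product: 9 3,5-bis(methoxymethoxy)-2-methyl-6-(propan-2-yloxy)benzaldehyde
Conditions: 2-iodopropane, K2CO3, DMF, 60 °C
Reagents that add atoms: 2-iodopropane CC(C)I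
Why: Williamson etherification of the acidic salicylaldehyde hydroxyl with a secondary iodide, as in standard preparations of 2-isopropoxybenzaldehydes.

Step 6
Reactants: 9 3,5-bis(methoxymethoxy)-2-methyl-6-(propan-2-yloxy)benzaldehyde
Product: 10 3-ethynyl-1,5-bis(methoxymethoxy)-2-methyl-4-(propan-2-yloxy)benzene
Conditions: dimethyl (1-diazo-2-oxopropyl)phosphonate, K2CO3, MeOH, 0 °C to rt
Reagents that add atoms: dimethyl (1-diazo-2-oxopropyl)phosphonate COP(=O)(OC)C(=[N+]=[N-])C(C)=O
Why: Ohira–Bestmann modification of the Seyferth–Gilbert homologation (olefination to a diazoalkene, loss of N2, 1,2-hydrogen shift) should give the terminal alkyne under mild base that leaves the acetals untouched.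

Step 7
Reactants: 10 3-ethynyl-1,5-bis(methoxymethoxy)-2-methyl-4-(propan-2-yloxy)benzene
Product: 11 6,8-bis(methoxymethoxy)-2,2,5-trimethyl-2H-chromene
Conditions: [(XPhos)Au(NCMe)]SbF6 (5 mol %), 4 Å MS, MeNO2, 80 °C
Reagents that add atoms: none
Why: Proposed new method: the cationic monovalent gold centre should activate the terminal alkyne of 10, the isopropyl methine C–H, held in a six-membered array (H–C–O–C8a=C4a–C) over the internal alkyne carbon, should transfer hydride to that carbon anti to gold, and the resulting aryloxocarbenium/(Z)-vinylgold zwitterion should collapse by attack of the gold-bearing carbon on the oxocarbenium carbon with release of the catalyst. The closest known reaction type is the gold- or platinum-catalysed 1,5-hydride shift/cyclization (hydroalkylation) of alkynyl alkyl ethers to cyclohexenes with a new quaternary carbon next to oxygen, together with the Lewis-acid hydride shift/cyclization of aryl alkyl ethers onto benzylidene malonates that gives chromans; what is new is an aryl isopropyl ether as the donor paired with an ortho-ethynyl acceptor. The 2H-pyran ring closes as a formal 6-endo-dig hydroalkylation in which the two alkyne carbons become C4 and C3 and the former methine carbon becomes C2. No stereocentre is formed, and the cis geometry of C3=C4 follows from the anti hydroauration, which places gold cis to the aryl carbon. The step needs hydride transfer to outrun 5-endo attack of the ether oxygen on the alkyne and alkyne hydration: a tertiary C–H is the best hydride donor, isopropyl is a poor migrating group, the two ortho substituents twist the isopropoxy group out of the ring plane so that the oxygen lone pair supports the oxocarbenium, and dry conditions exclude water.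

Step 8
Reactants: 12 3-phenylpropanoyl chloride
Product: 13 N-methoxy-N-methyl-3-phenylpropanamide
Conditions: MeNHOMe·HCl, Et3N, CH2Cl2, 0 °C to rt
Reagents that add atoms: N,O-dimethylhydroxylamine hydrochloride CNOC.Cl
Why: N-acylation of the amine by the acid chloride gives the Weinreb amide.

Step 9
Reactants: 11 6,8-bis(methoxymethoxy)-2,2,5-trimethyl-2H-chromene; 13 N-methoxy-N-methyl-3-phenylpropanamide
Product: 16 1-[6,8-bis(methoxymethoxy)-2,2,5-trimethyl-2H-chromen-7-yl]-3-phenylpropan-1-one, via 7-lithiochromene 14 (not isolated), via lithium hemiaminal alkoxide 15 (not isolated)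
Conditions: n-BuLi, THF, 0 °C; then 13, −78 °C to rt; aq NH4Cl
Reagents that add atoms: n-butyllithium [Li]CCCC (lithium of 14 and 15 only)
Why: Directed ortho-metalation at the only aromatic C–H, flanked by two coordinating MOM ethers, followed by Weinreb ketone synthesis, in which the chelated tetrahedral adduct should prevent over-addition.

Step 10
Reactants: 16 1-[6,8-bis(methoxymethoxy)-2,2,5-trimethyl-2H-chromen-7-yl]-3-phenylpropan-1-one
Product: 17 1-(6,8-dihydroxy-2,2,5-trimethyl-2H-chromen-7-yl)-3-phenylpropan-1-one
Conditions: HCl (3 M), MeOH, 40 °C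
Reagents that add atoms: none
Why: Acid-catalysed acetal exchange (MOM cleavage) in methanol, conditions under which 2,2-dimethyl-2H-chromenes are routinely retained.

Step 11
Reactants: 17 1-(6,8-dihydroxy-2,2,5-trimethyl-2H-chromen-7-yl)-3-phenylpropan-1-one; 18 3-methylbut-2-en-1-yl acetate (prenyl acetate)
Product: 19 (5S)-8-hydroxy-2,2,5-trimethyl-5-(3-methylbut-2-en-1-yl)-7-(3-phenylpropanoyl)-2H-chromen-6(5H)-one
Conditions: Pd2(dba)3·CHCl3 (2.5 mol %), (R,R)-DACH-phenyl Trost ligand (7.5 mol %), K2CO3, 1,4-dioxane, rt
Reagents that add atoms: none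
Why: Tsuji–Trost asymmetric allylic alkylation with dearomatisation, in which zerovalent palladium ionises 18, the phenoxide should attack the unsubstituted terminus of the π-prenyl complex through C5 (the only ring carbon ortho to one phenolic oxygen and para to the other that carries neither oxygen nor the acyl group), reversible O-prenylation drains into irreversible C-alkylation, and the chiral pocket of the ligand selects the face of the phenoxide and so sets the S-configured quaternary centre.

**Compound list**

1 | 4-methylbenzene-1,3-diol | Cc1ccc(O)cc1O | starting material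
2 | N-[(2,4-dihydroxy-5-methylphenyl)methylidene]-N-methylmethanaminium chloride (not isolated) | C[N+](C)=Cc1cc(C)c(O)cc1O.[Cl-] | intermediate
3 | 2,4-dihydroxy-5-methylbenzaldehyde | Cc1cc(C=O)c(O)cc1O | intermediate
4 | 2,4-bis(methoxymethoxy)-5-methylbenzaldehyde | COCOc1cc(OCOC)c(C=O)cc1C | intermediate
5 | 2,4-bis(methoxymethoxy)-5-methylphenyl formate (not isolated) | COCOc1cc(OCOC)c(OC=O)cc1C | intermediate
6 | 2,4-bis(methoxymethoxy)-5-methylphenol | COCOc1cc(OCOC)c(O)cc1C | intermediate
7 | 2-(hydroxymethyl)-4,6-bis(methoxymethoxy)-3-methylphenol, present as its magnesium salt (not isolated) | COCOc1cc(OCOC)c(O)c(CO)c1C | intermediate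
8 | 2-hydroxy-3,5-bis(methoxymethoxy)-6-methylbenzaldehyde | COCOc1cc(OCOC)c(O)c(C=O)c1C | intermediate
9 | 3,5-bis(methoxymethoxy)-2-methyl-6-(propan-2-yloxy)benzaldehyde | COCOc1cc(OCOC)c(OC(C)C)c(C=O)c1C | intermediate
10 | 3-ethynyl-1,5-bis(methoxymethoxy)-2-methyl-4-(propan-2-yloxy)benzene | COCOc1cc(OCOC)c(OC(C)C)c(C#C)c1C | intermediate
11 | 6,8-bis(methoxymethoxy)-2,2,5-trimethyl-2H-chromene | COCOc1cc(OCOC)c2OC(C)(C)C=Cc2c1C | intermediate
12 | 3-phenylpropanoyl chloride | O=C(Cl)CCc1ccccc1 | starting material
13 | N-methoxy-N-methyl-3-phenylpropanamide | CON(C)C(=O)CCc1ccccc1 | intermediate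
14 | [6,8-bis(methoxymethoxy)-2,2,5-trimethyl-2H-chromen-7-yl]lithium (not isolated) | [Li]c1c(OCOC)c(C)c2C=CC(C)(C)Oc2c1OCOC | intermediate
15 | lithium 1-[6,8-bis(methoxymethoxy)-2,2,5-trimethyl-2H-chromen-7-yl]-1-[methoxy(methyl)amino]-3-phenylpropan-1-olate (not isolated) | [Li]OC(CCc1ccccc1)(N(C)OC)c1c(OCOC)c(C)c2C=CC(C)(C)Oc2c1OCOC | intermediate
16 | 1-[6,8-bis(methoxymethoxy)-2,2,5-trimethyl-2H-chromen-7-yl]-3-phenylpropan-1-one | COCOc1c(C(=O)CCc2ccccc2)c(OCOC)c2OC(C)(C)C=Cc2c1C | intermediate
17 | 1-(6,8-dihydroxy-2,2,5-trimethyl-2H-chromen-7-yl)-3-phenylpropan-1-one | CC1(C)C=Cc2c(C)c(O)c(C(=O)CCc3ccccc3)c(O)c2O1 | intermediate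
18 | 3-methylbut-2-en-1-yl acetate | CC(=O)OCC=C(C)C | starting material
19 | (5S)-8-hydroxy-2,2,5-trimethyl-5-(3-methylbut-2-en-1-yl)-7-(3-phenylpropanoyl)-2H-chromen-6(5H)-one | CC(C)=CC[C@]1(C)C(=O)C(C(=O)CCc2ccccc2)=C(O)C2=C1C=CC(C)(C)O2 | target

**Count**

Total steps: 11 (step 8 is a one-step side branch). Longest linear sequence: 10 steps (steps 1 to 7 and 9 to 11) from 4-methylresorcinol.

**Steps most likely to fail**

1. Step 7 (Proposed new method). Hydride transfer from the aryl ether methine may be too slow, so that alkyne hydration, oligomerisation or oxy-auration with loss of the isopropyl group takes over. The fallback uses known chemistry, sets out from 6 and comes back at 11. Phenol 6 is O-alkylated with 3-chloro-3-methylbut-1-yne (CuCl2 cat., DBU, MeCN, 0 °C) to 1,5-bis(methoxymethoxy)-2-methyl-4-[(2-methylbut-3-yn-2-yl)oxy]benzene F1. Heating F1 (o-xylene, 140 °C) should bring about the aryl propargyl Claisen rearrangement into the single free ortho position, 1,5-hydrogen shift and oxa-6π electrocyclisation to chromene 11. Steps 4 to 6 are then not needed.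

2. Step 11. Facial discrimination of the hindered phenoxide by the chiral π-prenyl palladium complex may be poor, or O-alkylation may compete. The fallback sets out from 17 and comes back at 19. Compound 17 is C-prenylated without asymmetric induction (1-bromo-3-methylbut-2-ene, NaOMe, MeOH, 0 °C, the classical nuclear alkylation of acylphenols) to racemic 8-hydroxy-2,2,5-trimethyl-5-(3-methylbut-2-en-1-yl)-7-(3-phenylpropanoyl)-2H-chromen-6(5H)-one F2. The racemate is resolved by preparative HPLC on an amylose tris(3,5-dimethylphenylcarbamate) phase, which gives 19 and leaves the (5R)-enantiomer F3. The configuration is to be assigned by electronic circular dichroism against calculation.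

3. Step 4. Formylation at the ortho carbon flanked by the methyl group may be sluggish, with oxidative degradation of the electron-rich phenol on prolonged heating. The fallback sets out from 6 and comes back at 10, replacing formylation and homologation by cross-coupling. Phenol 6 is iodinated ortho to the hydroxyl (N-iodosuccinimide, DMF, 0 °C) to 2-iodo-4,6-bis(methoxymethoxy)-3-methylphenol F4. This is alkylated (2-iodopropane, K2CO3, DMF, 60 °C) to 3-iodo-1,5-bis(methoxymethoxy)-2-methyl-4-(propan-2-yloxy)benzene F5. Sonogashira coupling with ethynyltrimethylsilane (PdCl2(PPh3)2, CuI, Et3N, 50 °C) gives {[2,4-bis(methoxymethoxy)-3-methyl-6-(propan-2-yloxy)phenyl]ethynyl}trimethylsilane F6, and K2CO3 in MeOH removes the silyl group to give 10.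

**Further compounds**

F1 | step 7 | 1,5-bis(methoxymethoxy)-2-methyl-4-[(2-methylbut-3-yn-2-yl)oxy]benzene | COCOc1cc(OCOC)c(OC(C)(C)C#C)cc1C
F2 | step 11 | racemic 8-hydroxy-2,2,5-trimethyl-5-(3-methylbut-2-en-1-yl)-7-(3-phenylpropanoyl)-2H-chromen-6(5H)-one | CC(C)=CCC1(C)C(=O)C(C(=O)CCc2ccccc2)=C(O)C2=C1C=CC(C)(C)O2
F3 | step 11 | (5R)-8-hydroxy-2,2,5-trimethyl-5-(3-methylbut-2-en-1-yl)-7-(3-phenylpropanoyl)-2H-chromen-6(5H)-one | CC(C)=CC[C@@]1(C)C(=O)C(C(=O)CCc2ccccc2)=C(O)C2=C1C=CC(C)(C)O2
F4 | step 4 | 2-iodo-4,6-bis(methoxymethoxy)-3-methylphenol | COCOc1cc(OCOC)c(O)c(I)c1C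
F5 | step 4 | 3-iodo-1,5-bis(methoxymethoxy)-2-methyl-4-(propan-2-yloxy)benzene | COCOc1cc(OCOC)c(OC(C)C)c(I)c1C
F6 | step 4 | {[2,4-bis(methoxymethoxy)-3-methyl-6-(propan-2-yloxy)phenyl]ethynyl}trimethylsilane | COCOc1cc(OCOC)c(OC(C)C)c(C#C[Si](C)(C)C)c1C
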